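**Plan**

Ring labels: ring C is the central butyrylphloroglucinol ring (butyryl on position 1, oxygens on 2, 4 and 6, bridges on 3 and 5); rings A and B are each counted from the bridge carbon as position 1 (ring A: 2 OH, 3 CH3, 4 OCH3, 5 butyryl, 6 OH; ring B: 2 OH, 3 butyryl, 4 OH, 5 CH3, 6 OCH3).
Retrosynthesis: the seven phenols are masked as benzyl ethers, then the two aryl C–O bonds to the methoxy groups (position 4 of ring A, position 6 of ring B) are cut back to C–F, then the two bridge bonds from the CH2 groups to positions 3 and 5 of ring C, then in each terminal ring the C–butyryl and C–CH2 bonds, down to 1-fluoro-3,5-dimethoxybenzene.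
Enabling feature: the methoxy carbon of ring A (position 4) is ortho and that of ring B (position 6) is para to the butyryl carbonyl carbon of its own ring, and each is meta to the two other oxygen-bearing carbons of that ring, so a fluorine at these two carbons can be displaced by methoxide and also marks which oxygen of each terminal ring becomes the methyl ether.
Forward: no ring is built; the fluorinated rings A and B are made from one common fluorotoluene, ring C is given one benzyl ether on its 4-oxygen, rings A and then B are joined to it through ortho-quinone methides, the six remaining phenols are benzylated, both fluorides are exchanged for methoxide in one operation and the benzyl groups are removed by hydrogenolysis.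
Stereochemistry: the target has no stereocenter and no stereogenic double bond, so nothing has to be controlled.

Key step: step 14

Assumption: N-methoxy-N-methylbutanamide and butyrylphloroglucinol are taken as purchasable; the only chiral species on the route, a lithium hemiaminal alkoxide, is transient and racemic.

**Route**

Step 1
Reactants: 1 1-fluoro-3,5-dimethoxybenzene
Product: 3 2-fluoro-4,6-dimethoxybenzaldehyde, via iminium salt 2 (not isolated)
Conditions: POCl3, DMF, 0 °C to 70 °C; then H2O
Reagents that add atoms: N,N-dimethylformamide, CN(C)C=O; water, O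
Why: Vilsmeier–Haack formylation attacks the carbon that is para to one methoxy group and ortho to the other and to the small fluorine, which is as activated as the carbon between the two methoxy groups but less hindered, so the 2-fluoro aldehyde should predominate and the minor 4-fluoro isomer can be removed by crystallisation.

Step 2
Reactants: 3 2-fluoro-4,6-dimethoxybenzaldehyde
Product: 5 1-fluoro-3,5-dimethoxy-2-methylbenzene, via benzylic alcohol 4 (not isolated)
Conditions: H2 (3 atm), 10% Pd/C, AcOH, 50 °C
Reagents that add atoms: none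
Why: Catalytic hydrogenation of the electron-rich aldehyde gives the benzylic alcohol, which undergoes acid-assisted benzylic hydrogenolysis to the methyl group while aryl C–F and aryl C–O bonds are inert under these conditions.

Step 3
Reactants: 5 1-fluoro-3,5-dimethoxy-2-methylbenzene, 6 butanoyl chloride
Product: 7 1-(2-fluoro-4,6-dimethoxy-3-methylphenyl)butan-1-one
Conditions: AlCl3, CH2Cl2, 0 °C
Reagents that add atoms: butanoyl chloride 6, CCCC(=O)Cl
Why: Friedel–Crafts acylation goes to the ring carbon para to a methoxy group and next to fluorine and not to the hindered carbon between the two methoxy groups, which places the butyryl group ortho to fluorine as ring A requires.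

Step 4
Reactants: 7 1-(2-fluoro-4,6-dimethoxy-3-methylphenyl)butan-1-one
Product: 8 1-(2-fluoro-4,6-dihydroxy-3-methylphenyl)butan-1-one
Conditions: BBr3, CH2Cl2, −78 °C to rt; then H2O
Reagents that add atoms: none
Why: Lewis acid ether cleavage by BBr3 removes both aryl methyl groups as bromomethane and leaves the aryl fluoride and the ketone untouched.

Step 5
Reactants: 8 1-(2-fluoro-4,6-dihydroxy-3-methylphenyl)butan-1-one
Product: 9 1-{3-[(dimethylamino)methyl]-6-fluoro-2,4-dihydroxy-5-methylphenyl}butan-1-one
Conditions: 37% aq CH2O, 40% aq Me2NH, EtOH, 0 °C to rt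
Reagents that add atoms: formaldehyde, C=O; dimethylamine, CNC
Why: In this phenolic Mannich reaction the only unsubstituted ring carbon, between the two hydroxyl groups, is aminomethylated, and excess amine at low temperature suppresses methylene-bis-phenol formation.

Step 6
Reactants: 5 1-fluoro-3,5-dimethoxy-2-methylbenzene
Product: 11 2-fluoro-4,6-dimethoxy-3-methylbenzaldehyde, via iminium salt 10 (not isolated)
Conditions: POCl3, DMF, 0 °C to 70 °C; then H2O
Reagents that add atoms: N,N-dimethylformamide, CN(C)C=O; water, O
Why: A second Vilsmeier–Haack formylation, again para to a methoxy group and next to fluorine and not between the two methoxy groups, installs the carbon that becomes the bridge carbon of ring B.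

Step 7
Reactants: 11 2-fluoro-4,6-dimethoxy-3-methylbenzaldehyde
Product: 13 1-(2-fluoro-4,6-dimethoxy-3-methylphenyl)-N,N-dimethylmethanamine, via iminium acetate 12 (not isolated)
Conditions: Me2NH (2 M in THF), NaBH(OAc)3, AcOH, 1,2-dichloroethane, rt
Reagents that add atoms: dimethylamine, CNC
Why: In this reductive amination NaBH(OAc)3 reduces the iminium ion faster than the aldehyde, and the benzylic amine formed both blocks this ring position and later serves as the leaving group.

Step 8
Reactants: 13 1-(2-fluoro-4,6-dimethoxy-3-methylphenyl)-N,N-dimethylmethanamine, 14 N-methoxy-N-methylbutanamide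
Product: 17 1-{3-[(dimethylamino)methyl]-4-fluoro-2,6-dimethoxy-5-methylphenyl}butan-1-one, via aryllithium 15 (not isolated), via lithium hemiaminal alkoxide 16 (not isolated)
Conditions: n-BuLi, TMEDA, THF, 0 °C; then 14, −78 °C to rt; aq NH4Cl
Reagents that add atoms: N-methoxy-N-methylbutanamide 14, CCCC(=O)N(C)OC
Why: In this directed ortho-metalation the single remaining ring hydrogen lies between two methoxy groups and not beside fluorine, so no aryne can form, and the Weinreb amide acylates the aryllithium once because the chelated tetrahedral adduct survives until work-up.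

Step 9
Reactants: 17 1-{3-[(dimethylamino)methyl]-4-fluoro-2,6-dimethoxy-5-methylphenyl}butan-1-one
Product: 18 1-{3-[(dimethylamino)methyl]-4-fluoro-2,6-dihydroxy-5-methylphenyl}butan-1-one
Conditions: BBr3 (excess), CH2Cl2, −78 °C to rt; then H2O, NaHCO3 to pH 8
Reagents that add atoms: none
Why: Both methoxy groups flank the ketone and are cleaved readily in this BBr3 demethylation (one further equivalent is bound by the amine), and tertiary benzylic amines are known to survive it, so the ring B Mannich base is set free on neutral work-up.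

Step 10
Reactants: 19 1-(2,4,6-trihydroxyphenyl)butan-1-one
Product: 20 1-[4-(benzyloxy)-2,6-dihydroxyphenyl]butan-1-one
Conditions: BnBr (1.0 equiv), K2CO3 (1.0 equiv), acetone, rt to 40 °C
Reagents that add atoms: benzyl bromide, BrCc1ccccc1
Why: In this Williamson etherification the hydroxyl para to the acyl group is the most acidic and the only one not hydrogen-bonded to the ketone, so one equivalent each of base and benzyl bromide should give mainly the 4-benzyl ether, with di-O-benzyl and C-benzyl by-products removed by chromatography.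

Step 11
Reactants: 9 1-{3-[(dimethylamino)methyl]-6-fluoro-2,4-dihydroxy-5-methylphenyl}butan-1-one, 20 1-[4-(benzyloxy)-2,6-dihydroxyphenyl]butan-1-one
Product: 22 1-{4-(benzyloxy)-3-[(3-butanoyl-4-fluoro-2,6-dihydroxy-5-methylphenyl)methyl]-2,6-dihydroxyphenyl}butan-1-one, via ring A ortho-quinone methide 21 (not isolated)
Conditions: 20 (3 equiv), 1,4-dioxane, 100 °C, N2 stream
Reagents that add atoms: none
Why: Thermal loss of dimethylamine from the zwitterionic Mannich base gives an ortho-quinone methide that is trapped at one of the two equivalent free carbons of 20, each ortho to one free hydroxyl and para to the other (Mannich-base alkylation, a Michael-type C-alkylation); the excess of 20 favours monoalkylation and ring A has no free carbon with which to react with itself.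

Step 12
Reactants: 22 A–C dimer (name as in step 11), 18 1-{3-[(dimethylamino)methyl]-4-fluoro-2,6-dihydroxy-5-methylphenyl}butan-1-one
Product: 24 1-{4-(benzyloxy)-3-[(3-butanoyl-4-fluoro-2,6-dihydroxy-5-methylphenyl)methyl]-5-[(3-butanoyl-6-fluoro-2,4-dihydroxy-5-methylphenyl)methyl]-2,6-dihydroxyphenyl}butan-1-one, via ring B ortho-quinone methide 23 (not isolated)
Conditions: 1,4-dioxane, 100 °C, N2 stream
Reagents that add atoms: none
Why: This is the same Mannich-base alkylation through the ring B ortho-quinone methide, and ring C of 22 carries the only unsubstituted nucleophilic carbon of either partner, so the second bridge can form at one place only.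

Step 13
Reactants: 24 difluoro trimer with one benzyl ether on ring C (name as in step 12)
Product: 25 hepta-O-benzyl ether of the difluoro trimer (fluorine on position 4 of ring A and position 6 of ring B)
Conditions: BnBr (excess), K2CO3, n-Bu4NI (cat.), DMF, 50 °C
Reagents that add atoms: benzyl bromide, BrCc1ccccc1
Why: In this sixfold Williamson etherification ring C already carries one benzyl ether and every ring carbon is substituted, so C-alkylation would cost aromaticity, K2CO3 in a dipolar aprotic solvent favours O-alkylation, and warming with n-Bu4NI brings the hydrogen-bonded ortho-acyl phenols to reaction.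

Step 14
Reactants: 25 hepta-O-benzyl difluoro trimer, 26 sodium methoxide
Product: 28 hepta-O-benzyl ether of the target (methoxy on position 4 of ring A and position 6 of ring B), via monofluoro monomethoxy ether 27 (not isolated)
Conditions: NaOMe (excess), DMSO–MeOH (5:1), 90 °C
Reagents that add atoms: sodium methoxide 26, C[O-].[Na+]
Why: Methoxide adds to the fluorine-bearing carbon at position 4 of ring A and, more slowly, to that at position 6 of ring B, giving in each case a Meisenheimer anion whose charge rests on the carbon that carries the butyryl group (ortho in ring A, para in ring B) and is eased inductively by the two benzyloxy groups meta to the site of attack, after which fluoride is expelled (addition–elimination SNAr). The closest known reaction type is the exchange of fluoride for alkoxide in ortho- and para-fluoroaryl ketones. No ring is closed and no stereocenter is formed. The step needs chemoselectivity for the two C–F carbons over the seven benzyloxy-bearing carbons, the benzylic ether carbons and the ketones; it is secured because fluorine both accelerates the addition most and is by far the best leaving group, while the methanol co-solvent keeps the ketones from being held as enolates that would cancel their activation. The position of each methoxy group is not decided here: it was fixed when the fluorine of 1 was carried into rings A and B between the methyl group and the acyl or bridge carbon. Because the ring B ketone is twisted by its two flanking ethers, heating in DMSO is planned and ring A is expected to react first, through 27.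

Step 15
Reactants: 28 hepta-O-benzyl ether of the target
Product: 29 1-{3-[(3-butanoyl-2,6-dihydroxy-4-methoxy-5-methylphenyl)methyl]-5-[(3-butanoyl-2,4-dihydroxy-6-methoxy-5-methylphenyl)methyl]-2,4,6-trihydroxyphenyl}butan-1-one (CNP0171986.0)
Conditions: H2 (1 atm), 10% Pd/C, EtOAc–MeOH, rt
Reagents that add atoms: none
Why: Hydrogenolysis over Pd/C cleaves the seven benzyl ethers as toluene, while aryl methyl ethers, the diarylmethane bridges and the hindered aryl ketones are not reduced at ambient pressure.

**Compound list**

1 | 1-fluoro-3,5-dimethoxybenzene | COc1cc(F)cc(OC)c1 | starting material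
2 | N-[(2-fluoro-4,6-dimethoxyphenyl)methylidene]-N-methylmethanaminium dichlorophosphate | COc1cc(OC)c(C=[N+](C)C)c(F)c1.[O-]P(=O)(Cl)Cl | intermediate
3 | 2-fluoro-4,6-dimethoxybenzaldehyde | COc1cc(OC)c(C=O)c(F)c1 | intermediate
4 | (2-fluoro-4,6-dimethoxyphenyl)methanol | COc1cc(OC)c(CO)c(F)c1 | intermediate
5 | 1-fluoro-3,5-dimethoxy-2-methylbenzene | COc1cc(OC)c(C)c(F)c1 | intermediate
6 | butanoyl chloride | CCCC(=O)Cl | starting material
7 | 1-(2-fluoro-4,6-dimethoxy-3-methylphenyl)butan-1-one | CCCC(=O)c1c(F)c(C)c(OC)cc1OC | intermediate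
8 | 1-(2-fluoro-4,6-dihydroxy-3-methylphenyl)butan-1-one | CCCC(=O)c1c(F)c(C)c(O)cc1O | intermediate
9 | 1-{3-[(dimethylamino)methyl]-6-fluoro-2,4-dihydroxy-5-methylphenyl}butan-1-one (ring A Mannich base) | CCCC(=O)c1c(F)c(C)c(O)c(CN(C)C)c1O | intermediate
10 | N-[(2-fluoro-4,6-dimethoxy-3-methylphenyl)methylidene]-N-methylmethanaminium dichlorophosphate | COc1cc(OC)c(C)c(F)c1C=[N+](C)C.[O-]P(=O)(Cl)Cl | intermediate
11 | 2-fluoro-4,6-dimethoxy-3-methylbenzaldehyde | COc1cc(OC)c(C)c(F)c1C=O | intermediate
12 | N-[(2-fluoro-4,6-dimethoxy-3-methylphenyl)methylidene]-N-methylmethanaminium acetate | COc1cc(OC)c(C)c(F)c1C=[N+](C)C.CC(=O)[O-] | intermediate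
13 | 1-(2-fluoro-4,6-dimethoxy-3-methylphenyl)-N,N-dimethylmethanamine | COc1cc(OC)c(C)c(F)c1CN(C)C | intermediate
14 | N-methoxy-N-methylbutanamide | CCCC(=O)N(C)OC | starting material
15 | {3-[(dimethylamino)methyl]-4-fluoro-2,6-dimethoxy-5-methylphenyl}lithium | [Li]c1c(OC)c(C)c(F)c(CN(C)C)c1OC | intermediate
16 | lithium 1-{3-[(dimethylamino)methyl]-4-fluoro-2,6-dimethoxy-5-methylphenyl}-1-[methoxy(methyl)amino]butan-1-olate (racemic) | CCCC(O[Li])(N(C)OC)c1c(OC)c(C)c(F)c(CN(C)C)c1OC | intermediate
17 | 1-{3-[(dimethylamino)methyl]-4-fluoro-2,6-dimethoxy-5-methylphenyl}butan-1-one | CCCC(=O)c1c(OC)c(C)c(F)c(CN(C)C)c1OC | intermediate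
18 | 1-{3-[(dimethylamino)methyl]-4-fluoro-2,6-dihydroxy-5-methylphenyl}butan-1-one (ring B Mannich base) | CCCC(=O)c1c(O)c(C)c(F)c(CN(C)C)c1O | intermediate
19 | 1-(2,4,6-trihydroxyphenyl)butan-1-one | CCCC(=O)c1c(O)cc(O)cc1O | starting material
20 | 1-[4-(benzyloxy)-2,6-dihydroxyphenyl]butan-1-one (ring C with its 4-oxygen benzylated) | CCCC(=O)c1c(O)cc(OCc2ccccc2)cc1O | intermediate
21 | 4-butanoyl-3-fluoro-5-hydroxy-2-methyl-6-methylidenecyclohexa-2,4-dien-1-one | CCCC(=O)C1=C(O)C(=C)C(=O)C(C)=C1F | intermediate
22 | 1-{4-(benzyloxy)-3-[(3-butanoyl-4-fluoro-2,6-dihydroxy-5-methylphenyl)methyl]-2,6-dihydroxyphenyl}butan-1-one (A–C dimer) | CCCC(=O)c1c(O)cc(OCc2ccccc2)c(Cc2c(O)c(C)c(F)c(C(=O)CCC)c2O)c1O | intermediate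
23 | 2-butanoyl-5-fluoro-3-hydroxy-4-methyl-6-methylidenecyclohexa-2,4-dien-1-one | CCCC(=O)C1=C(O)C(C)=C(F)C(=C)C1=O | intermediate
24 | 1-{4-(benzyloxy)-3-[(3-butanoyl-4-fluoro-2,6-dihydroxy-5-methylphenyl)methyl]-5-[(3-butanoyl-6-fluoro-2,4-dihydroxy-5-methylphenyl)methyl]-2,6-dihydroxyphenyl}butan-1-one (difluoro trimer, one benzyl ether on ring C) | CCCC(=O)c1c(O)c(Cc2c(O)c(C)c(F)c(C(=O)CCC)c2O)c(OCc2ccccc2)c(Cc2c(O)c(C(=O)CCC)c(O)c(C)c2F)c1O | intermediate
25 | hepta-O-benzyl ether of the difluoro trimer (fluorine on position 4 of ring A and position 6 of ring B) | CCCC(=O)c1c(OCc2ccccc2)c(Cc2c(OCc3ccccc3)c(C)c(F)c(C(=O)CCC)c2OCc2ccccc2)c(OCc2ccccc2)c(Cc2c(OCc3ccccc3)c(C(=O)CCC)c(OCc3ccccc3)c(C)c2F)c1OCc1ccccc1 | intermediate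
26 | sodium methoxide | C[O-].[Na+] | starting material
27 | hepta-O-benzyl trimer with methoxy on position 4 of ring A and fluorine on position 6 of ring B | CCCC(=O)c1c(OCc2ccccc2)c(Cc2c(OCc3ccccc3)c(C)c(OC)c(C(=O)CCC)c2OCc2ccccc2)c(OCc2ccccc2)c(Cc2c(OCc3ccccc3)c(C(=O)CCC)c(OCc3ccccc3)c(C)c2F)c1OCc1ccccc1 | intermediate
28 | hepta-O-benzyl ether of the target | CCCC(=O)c1c(OCc2ccccc2)c(Cc2c(OCc3ccccc3)c(C)c(OC)c(C(=O)CCC)c2OCc2ccccc2)c(OCc2ccccc2)c(Cc2c(OCc3ccccc3)c(C(=O)CCC)c(OCc3ccccc3)c(C)c2OC)c1OCc1ccccc1 | intermediate
29 | 1-{3-[(3-butanoyl-2,6-dihydroxy-4-methoxy-5-methylphenyl)methyl]-5-[(3-butanoyl-2,4-dihydroxy-6-methoxy-5-methylphenyl)methyl]-2,4,6-trihydroxyphenyl}butan-1-one (CNP0171986.0) | CCCC(=O)c1c(O)c(Cc2c(O)c(C)c(OC)c(C(=O)CCC)c2O)c(O)c(Cc2c(O)c(C(=O)CCC)c(O)c(C)c2OC)c1O | target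

**Count and risks**

Total steps: 15. Longest linear sequence: 10 steps (steps 1, 2, 3, 4, 5, 11, 12, 13, 14, 15; the ring B branch through steps 1, 2, 6 to 9 and 12 to 15 is equally long).

Steps most likely to fail:

Step 14. The exchange on ring B may stop at 27, because the butyryl group para to the fluorine is turned out of the ring plane by its two neighbouring benzyloxy groups and then activates mainly inductively. On longer heating methoxide may instead attack benzylic ether carbons or hold the ketones as enolates. The fallback settles the ring B methyl ether before the rings are joined and exchanges only the ring A fluoride late; it sets out from 11 and comes back to the route at 28. Sodium methoxide in methanol at 60 °C should displace the fluoride of 11, which is ortho to a coplanar formyl group, to give 2,4,6-trimethoxy-3-methylbenzaldehyde F1. Reductive amination as in step 7, through the iminium acetate F2, gives the benzylic amine F3. Lithiation between two methoxy groups and acylation with 14 as in step 8, through the aryllithium F4 and the lithium hemiaminal alkoxide F5, gives the trimethoxy ketone F6. Excess BCl3 in CH2Cl2 should then remove only the two methyl groups whose oxygens can chelate boron together with the ketone oxygen; the methoxy group para to the ketone stays, and the product is the methoxy Mannich base F7. Heating F7 with 22 as in step 12 gives, through the ortho-quinone methide F8, the monofluoro hexaphenol F9. Benzylation as in step 13 gives the hepta-benzyl ether F10, and a single methoxide exchange on ring A, ortho to its ketone, gives 28.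

Step 13. Benzyl bromide is a soft electrophile, so ring C may be benzylated at carbon with loss of aromaticity. The hydrogen-bonded, doubly flanked phenols may also react incompletely, and the bridges may redistribute in base before every phenol is capped. The fallback caps the six free phenols as methoxymethyl ethers, introduced with a hard electrophile and removed by acid; it sets out from 24 and comes back at 29. MOMCl with iPr2NEt and n-Bu4NI in refluxing CH2Cl2 should give the hexa(methoxymethyl) mono-benzyl ether F11. The twofold methoxide exchange under the conditions of step 14, through the monomethoxy intermediate F12, gives the fully protected target F13, whose acetals are inert to methoxide. Aqueous HCl in THF–MeOH at 40 °C then frees six phenols to give the ring C mono-benzyl ether of the target F14, and hydrogenolysis as in step 15 gives 29.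

Step 11. The ring A quinone methide is flanked by two oxygen-bearing carbons and may form slowly or take dimethylamine back faster than it meets a carbon nucleophile, so that 9 is lost to oligomers while the new bridge redistributes at 100 °C. The fallback reverses the polarity at the A–C bridge, so that ring A reacts as the nucleophile through its single free carbon and 9 is not needed; it sets out from 18 (with 20 and 8) and comes back at 24. Heating 18 with an excess of 20 in dioxane, through 23, gives the B–C dimer F15. Formaldehyde and dimethylamine aminomethylate the one free carbon of ring C to give the dimer Mannich base F16. Heating F16 with 8 gives, through the ring C ortho-quinone methide F17, the trimer 24.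

Further compounds
F1 | step 14 | 2,4,6-trimethoxy-3-methylbenzaldehyde | COc1cc(OC)c(C)c(OC)c1C=O
F2 | step 14 | N-[(2,4,6-trimethoxy-3-methylphenyl)methylidene]-N-methylmethanaminium acetate | COc1cc(OC)c(C)c(OC)c1C=[N+](C)C.CC(=O)[O-]
F3 | step 14 | 1-(2,4,6-trimethoxy-3-methylphenyl)-N,N-dimethylmethanamine | COc1cc(OC)c(C)c(OC)c1CN(C)C
F4 | step 14 | {3-[(dimethylamino)methyl]-2,4,6-trimethoxy-5-methylphenyl}lithium | [Li]c1c(OC)c(C)c(OC)c(CN(C)C)c1OC
F5 | step 14 | lithium 1-{3-[(dimethylamino)methyl]-2,4,6-trimethoxy-5-methylphenyl}-1-[methoxy(methyl)amino]butan-1-olate (racemic) | CCCC(O[Li])(N(C)OC)c1c(OC)c(C)c(OC)c(CN(C)C)c1OC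
F6 | step 14 | 1-{3-[(dimethylamino)methyl]-2,4,6-trimethoxy-5-methylphenyl}butan-1-one | CCCC(=O)c1c(OC)c(C)c(OC)c(CN(C)C)c1OC
F7 | step 14 | 1-{3-[(dimethylamino)methyl]-2,6-dihydroxy-4-methoxy-5-methylphenyl}butan-1-one | CCCC(=O)c1c(O)c(C)c(OC)c(CN(C)C)c1O
F8 | step 14 | 2-butanoyl-3-hydroxy-5-methoxy-4-methyl-6-methylidenecyclohexa-2,4-dien-1-one | CCCC(=O)C1=C(O)C(C)=C(OC)C(=C)C1=O
F9 | step 14 | hexaphenol trimer with one benzyl ether on ring C, fluorine on ring A and methoxy on ring B | CCCC(=O)c1c(O)c(Cc2c(O)c(C)c(F)c(C(=O)CCC)c2O)c(OCc2ccccc2)c(Cc2c(O)c(C(=O)CCC)c(O)c(C)c2OC)c1O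
F10 | step 14 | hepta-O-benzyl trimer with fluorine on ring A and methoxy on ring B | CCCC(=O)c1c(OCc2ccccc2)c(Cc2c(OCc3ccccc3)c(C)c(F)c(C(=O)CCC)c2OCc2ccccc2)c(OCc2ccccc2)c(Cc2c(OCc3ccccc3)c(C(=O)CCC)c(OCc3ccccc3)c(C)c2OC)c1OCc1ccccc1
F11 | step 13 | hexa-O-(methoxymethyl) ether of 24 | CCCC(=O)c1c(OCOC)c(Cc2c(OCOC)c(C)c(F)c(C(=O)CCC)c2OCOC)c(OCc2ccccc2)c(Cc2c(OCOC)c(C(=O)CCC)c(OCOC)c(C)c2F)c1OCOC
F12 | step 13 | hexa-O-(methoxymethyl) mono-benzyl trimer with methoxy on ring A and fluorine on ring B | CCCC(=O)c1c(OCOC)c(Cc2c(OCOC)c(C)c(OC)c(C(=O)CCC)c2OCOC)c(OCc2ccccc2)c(Cc2c(OCOC)c(C(=O)CCC)c(OCOC)c(C)c2F)c1OCOC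
F13 | step 13 | hexa-O-(methoxymethyl) mono-benzyl ether of the target | CCCC(=O)c1c(OCOC)c(Cc2c(OCOC)c(C)c(OC)c(C(=O)CCC)c2OCOC)c(OCc2ccccc2)c(Cc2c(OCOC)c(C(=O)CCC)c(OCOC)c(C)c2OC)c1OCOC
F14 | step 13 | mono-benzyl ether of the target, benzyl on the 4-oxygen of ring C | CCCC(=O)c1c(O)c(Cc2c(O)c(C)c(OC)c(C(=O)CCC)c2O)c(OCc2ccccc2)c(Cc2c(O)c(C(=O)CCC)c(O)c(C)c2OC)c1O
F15 | step 11 | 1-{4-(benzyloxy)-3-[(3-butanoyl-6-fluoro-2,4-dihydroxy-5-methylphenyl)methyl]-2,6-dihydroxyphenyl}butan-1-one (B–C dimer) | CCCC(=O)c1c(O)cc(OCc2ccccc2)c(Cc2c(O)c(C(=O)CCC)c(O)c(C)c2F)c1O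
F16 | step 11 | Mannich base of the B–C dimer, dimethylaminomethyl on the free carbon of ring C | CCCC(=O)c1c(O)c(CN(C)C)c(OCc2ccccc2)c(Cc2c(O)c(C(=O)CCC)c(O)c(C)c2F)c1O
F17 | step 11 | ring C ortho-quinone methide of the B–C dimer | CCCC(=O)C1=C(O)C(Cc2c(O)c(C(=O)CCC)c(O)c(C)c2F)=C(OCc2ccccc2)C(=C)C1=O
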